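- The constants 2.29 M⁻¹ h⁻¹ for the step to E.X and 0.378 M⁻¹ h⁻¹ for the step to E.G set a fork for each molecule of E: its two roads run in the ratio of those constants times c(X) and c(G).

E 0.50 M; Q 110 mM (held); G 0.500 M; time 2.0 d

    Q ⇌ X, rate k1*(csat - [X]) (k1 = 6.00 h⁻¹, csat = 110 mM)
    E + X → E.X (k2 = 2.29 M⁻¹ h⁻¹)
    X → J (k3 = 0.00149 h⁻¹)
    E + G → E.G (k4 = 0.378 M⁻¹ h⁻¹)
    2 X → X2 (k5 = 9.87 M⁻¹ h⁻¹)

- a step written with two of one species runs at k times the square of its concentration and takes two of it each time
- at the start none of X is dissolved
- run time (flask): 2.0 d

- gamma: doubling the saturation concentration of Q, all else as stated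
- beta: doubling the transfer coefficient of step 1, all else as stated

- how much E.X there is at 2.0 d, in percent of the E charged
- concentration of X in solution at 25 h, in percent of saturation
- the change that raises the amount of E.X at 2.0 d, in percent of the E charged most ("none" if none brings more than 2 percentage points) (gamma / beta / none)
- amount of E.X at 2.0 d, in percent of the E charged, after gamma

- Turned round, the question is this: E goes mostly to E.G if c(G) stands above the level where the two roads run equally.
- That level needs c(X). Transfer has a time of 10.0 min, far shorter than the run, and the half-life of X towards J, 19 d, is long against it.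
- My reckoning therefore balances transfer against the pairing of X, which gives c(X) = 85.8 mM, or 78.0% of saturation.
- E's half-life by G's step, with G as charged, is 0.15 d, shorter than 25 h, so that balance should hold at 25 h. While E lasts it takes X at up to 0.0982 M h⁻¹, so this level leans high for the early hours.
- The crossover level c* of G is the E.X constant times c(X) over the E.G constant: 0.520 M. Its ratio to c(G) is the selectivity factor, and the chance of E.X at the fork is c*/(c* + c(G)).
- The charge of 0.500 M stands just under the crossover, so with c(X) at that balance the chance at the charged c(G) is 51.0%.
- G falls as E goes, with a mean near 0.377 M, which gives an estimate of 57.9% E.X.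
- Doubling saturation lifts the crossover to 0.896 M and the yield to 68.6%. Doubling transfer lifts the crossover to 0.576 M, less than gamma does.
- The forecast gives 56.4%, 78%, gamma and 67.4%, on the ground that “Doubling the saturation concentration raises X much more”. Its yield lies under mine.

- The simulation gives 55.6%, 78.0%, gamma with 11 percentage points against 2.8 points for beta, and 66.6%. In this flask, with 0.500 M of G against a crossover of 0.520 M, E, the limiting reagent, stands at 0% at 2.00 d, with E.X at 55.6% and E.G at 44.4%. The neighbour flask, charged with 1.2 M of G, stands above the crossover. There the same reckoning gives a mean c(G) of 1.03 M and a chance of 33.6% for E.X. In that neighbour flask E.G takes 68.8%, and E.X ends at 31.2%.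

All constants are those of an exercise; the result is computed.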